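**Plan**

1. Retrosynthetic cuts, in order: the C8–O acyl bond (urocanate); the O7–C4 bond of the hemiketal together with the C7–CH3 bond, which leads back to a six-membered pyranone ketal in which O8 instead of O7 holds C4; the pyranone back to a furan spanning C4–C7; the C7–C8 bond (Ni/Cr ring closure) and the C2–C3 bond (enolate alkylation); the C2/C9 carbons back to dichloroketene and (R)-α-phellandrene.
2. Enabling feature: the ring O7–C7–C6=C5–C4(OH) is the closed tautomer of a (Z)-γ-hydroxy enone (C4=O, C7–OH). The oxygen on the neighbouring C8 can hold the same C4 carbonyl in a six-membered ring O8–C8–C7–C6=C5–C4, which is the Achmatowicz product of a 2,5-bridged furan. C3 is the α-carbon of a β-keto ester in the open tautomer and can therefore equilibrate.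
3. Forward order of rings: cyclohexene (from 1) → furan (bought) → ten-membered carbocycle as a furanophane (step 10) → six-membered pyranone by photooxygenative ring expansion through a strained endoperoxide (step 13) → five-membered dihydrofuranol by methyl addition and ring contraction (step 14) → urocanate (step 16).
4. Stereochemistry: C14 from 1; C1 and C10 from the anti, cis-selective ketene [2+2]; C8 from catalyst-controlled transfer hydrogenation; C7 from convex-face methyl addition to the bridged pyranone; C4 from the bridging constraint; C3 from thermodynamic equilibration.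

Key step: step 14

Remark on numbering: locants follow eunicellane numbering (C1/C10 ring fusion, C2, C3 bearing CO2Me, C4 hemiketal, C5=C6, C7 bearing CH3, C8 bearing the acyloxy group, C9, C11(CH3)=C12, C13, C14 bearing isopropyl); the target is (1R,3R,4R,7S,8S,10R,14R).

Assumption: C3 is configurationally labile through the ring-opened β-keto ester, and the 3R configuration of the target (ester anti to the ring oxygen O7) is taken to be the thermodynamically preferred one.

**Route**

Step 1
Reactants: 1 (R)-(−)-α-phellandrene
Product: 2 cis-fused dichlorocyclobutanone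
Conditions: Cl3CCOCl, activated Zn, Et2O, sonication, 15–20 °C
Reagents that add atoms: trichloroacetyl chloride (source of dichloroketene), ClC(=O)C(Cl)(Cl)Cl
Why: Thermal ketene–alkene [2+2] cycloaddition, in which dichloroketene should add to the less hindered disubstituted double bond of the diene on the face anti to the isopropyl group, with the carbonyl carbon on the diene terminus, so that C1 and C10 become cis to each other and trans to the isopropyl group at C14.

Step 2
Reactants: 2 cis-fused dichlorocyclobutanone
Product: 3 cis-fused cyclobutanone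
Conditions: Zn, AcOH, 70 °C
Reagents that add atoms: none
Why: Reductive dechlorination of an α,α-dichloro ketone with zinc in acetic acid should leave the ring fusion and the trisubstituted alkene untouched.

Step 3
Reactants: 3 cis-fused cyclobutanone
Product: 4 (E)-dimethylaminomethylene cyclobutanone
Conditions: t-BuOCH(NMe2)2, neat, 60 °C
Reagents that add atoms: tert-butoxybis(dimethylamino)methane (Bredereck's reagent), CN(C)C(OC(C)(C)C)N(C)C
Why: Bredereck aminomethylenation can occur only at the single α-CH2 (C9), because the other α-position is the ring-fusion methine; the new carbon becomes C8.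

Step 4
Reactants: 4 (E)-dimethylaminomethylene cyclobutanone
Product: 5 ester acetal (CO2Me on C1, CH2CH(OMe)2 on C10, cis)
Conditions: p-TsOH·H2O (1.2 equiv), MeOH, reflux
Reagents that add atoms: methanol, CO
Why: Acidic methanolysis converts the vinylogous amide into a β-keto acetal whose strained cyclobutanone should open by retro-Claisen cleavage of the C2–C9 bond, giving the methyl ester on C1 and the acetal arm on C10 without touching a stereocentre.

Step 5
Reactants: 5 ester acetal
Product: 6 primary alcohol (C2 as CH2OH)
Conditions: LiAlH4, THF, 0 °C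
Reagents that add atoms: none
Why: Hydride reduction of the ester to the primary alcohol, to which the dimethyl acetal is inert.

Step 6
Reactants: 6 primary alcohol
Product: 7 primary iodide (C2 as CH2I)
Conditions: I2, PPh3, imidazole, CH2Cl2, 0 °C → rt
Reagents that add atoms: iodine, II
Why: Appel-type iodination (Garegg–Samuelsson conditions) of the primary alcohol, with imidazole buffering the acid-sensitive acetal.

Step 7
Reactants: 8 methyl 2-(furan-2-yl)acetate
Product: 9 methyl 2-(5-bromofuran-2-yl)acetate
Conditions: NBS, DMF, 0 °C, dark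
Reagents that add atoms: N-bromosuccinimide, O=C1CCC(=O)N1Br
Why: Electrophilic aromatic bromination should occur at the free α-position (C5) of the 2-alkylfuran.

Step 8
Reactants: 9 methyl 2-(5-bromofuran-2-yl)acetate; 7 primary iodide
Product: 10 alkylated bromofuryl ester acetal (both C3 epimers)
Conditions: LiHMDS, THF, −78 °C; then 7, DMPU, −78 → 0 °C
Reagents that add atoms: none
Why: SN2 alkylation of the furyl- and ester-stabilised lithium enolate by the primary iodide forms the C2–C3 bond; C3 forms as both epimers, which is accepted because this centre is equilibrated in step 14.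

Step 9
Reactants: 10 alkylated bromofuryl ester acetal
Product: 11 bromofuryl ester aldehyde (C8 aldehyde)
Conditions: PPTS, acetone/H2O (4:1), 50 °C
Reagents that add atoms: water, O
Why: Mild acid hydrolysis of the dimethyl acetal should unmask the C8 aldehyde while the bromofuran and the ester are tolerated.

Step 10
Reactants: 11 bromofuryl ester aldehyde
Product: 12 furanophane alcohol (ten-membered carbocycle; C3 and C8 epimer mixtures)
Conditions: CrCl2 (6 equiv), NiCl2 (cat.), degassed DMSO, rt, slow addition to 2 mM
Reagents that add atoms: none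
Why: Intramolecular Nozaki–Hiyama–Kishi coupling (Ni insertion into the furyl C–Br bond, transmetalation to Cr(III), addition to the aldehyde) should form C7–C8 and close the ten-membered carbocycle chemoselectively beside the ester, helped by high dilution and the rigid cis-cyclohexene; the C8 epimers converge in step 11.

Step 11
Reactants: 12 furanophane alcohol
Product: 13 furanophane ketone (C8 ketone)
Conditions: Dess–Martin periodinane, NaHCO3, CH2Cl2, 0 °C → rt
Reagents that add atoms: none
Why: Dess–Martin oxidation of the furyl carbinol converges both C8 epimers on one ketone.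

Step 12
Reactants: 13 furanophane ketone
Product: 14 (8S)-furanophane alcohol
Conditions: RuCl(p-cymene)[(S,S)-TsDPEN] (2 mol %), HCO2H/Et3N (5:2), CH2Cl2, rt
Reagents that add atoms: none
Why: Noyori asymmetric transfer hydrogenation, in which the (S,S)-TsDPEN–Ru hydride should treat the furan as the aryl group of an aryl alkyl ketone and give the 8S carbinol under catalyst control.

Step 13
Reactants: 14 (8S)-furanophane alcohol
Product: 18 bridged pyranone methyl ketal, via furan endoperoxide 15 (not isolated), via (Z)-enedione 16 (not isolated), via pyranone lactol 17 (not isolated)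
Conditions: O2, methylene blue (cat.), visible light, CH2Cl2/MeOH, −78 °C; Me2S, −78 °C → rt; then HC(OMe)3, PPTS (cat.), rt
Reagents that add atoms: oxygen, O=O; trimethyl orthoformate, COC(OC)OC
Why: Photooxygenative Achmatowicz rearrangement, in which singlet oxygen should add [4+2] to the electron-rich furan much faster than it undergoes an ene reaction with the trisubstituted alkene, reduction of the strained endoperoxide gives the (Z)-enedione, the C8 hydroxyl closes on C4 (6-exo-trig) to the bridged pyranone lactol, and orthoformate exchange locks it as the methyl ketal with C4 fixed by the cis-bridging requirement.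

Step 14
Reactants: 18 bridged pyranone methyl ketal
Product: 22 C8-hydroxy dihydrofuranol hemiketal, via methyl carbinol ketal 19 (not isolated), via pyranose lactol 20 (not isolated), via open hydroxy enone 21 (not isolated)
Conditions: MeLi, CeCl3, THF, −78 °C; then 1 M aq. HCl, THF, 0 °C → rt; then Et3N (cat.), CH2Cl2, rt
Reagents that add atoms: methyllithium, [Li]C; water, O
Why: Methylcerium adds 1,2 to the C7 ketone of the oxabicyclo[5.3.1] pyranone, and aqueous acid then hydrolyses the allylic C4 methyl ketal to lactol 20, which opens to the (Z)-γ-hydroxy enone 21 and recloses through the new C7 hydroxyl. The closest known reaction type is the pyranose-to-furanose ring contraction that follows carbonyl addition to an Achmatowicz pyranone, a ring–chain tautomerism under thermodynamic control. The five-membered ring closes by 5-exo-trig attack of O7 on the C4 carbonyl, while the six-membered ring is lost by the reverse of its 6-exo-trig hemiketalisation. C7 is set by attack on the convex face of the ketone, anti to the five-carbon bridge C9–C10–C1–C2–C3 that spans C8 and C4; C4 is fixed because the six-carbon tether from C8 to C3 can span the 2,5-positions of the dihydrofuran only cis; C3 should equilibrate through the enol of the β-keto ester in 21 to the configuration with the ester anti to the ring oxygen. The step needs ketone-over-ester and 1,2-over-1,4 chemoselectivity, which the oxophilic and weakly basic cerium reagent at −78 °C should secure. It also needs furanose-over-pyranose selectivity, which the less strained oxabicyclo[6.2.1] skeleton should provide and which acylation of O8 in step 16 makes irreversible.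

Step 15
Reactants: 23 1-methyl-1H-imidazole-4-carbaldehyde
Product: 24 (E)-N-methylurocanic acid
Conditions: malonic acid, pyridine, piperidine (cat.), 100 °C
Reagents that add atoms: malonic acid, OC(=O)CC(=O)O
Why: Knoevenagel–Doebner condensation with decarboxylation should give the (E)-acrylic acid selectively.

Step 16
Reactants: 22 C8-hydroxy dihydrofuranol hemiketal; 24 (E)-N-methylurocanic acid
Product: 25 target
Conditions: DCC, DMAP (cat.), CH2Cl2/DMF, rt
Reagents that add atoms: none
Why: Steglich esterification should acylate the secondary C8 hydroxyl in preference to the hindered tertiary hemiketal hydroxyl, and it removes the only hydroxyl that could reopen a pyranose form.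

**Compound list**

1 | (R)-(−)-α-phellandrene, (5R)-2-methyl-5-(propan-2-yl)cyclohexa-1,3-diene | CC1=CC[C@@H](C=C1)C(C)C | starting material
2 | (1R,2R,6R)-7,7-dichloro-5-methyl-2-(propan-2-yl)bicyclo[4.2.0]oct-4-en-8-one; cis-fused, four-membered ring anti to isopropyl, C=O on the bridgehead next to CH–iPr | O=C1[C@@H]2[C@@H](C(C)C)CC=C(C)[C@@H]2C1(Cl)Cl | intermediate
3 | (1R,2R,6R)-5-methyl-2-(propan-2-yl)bicyclo[4.2.0]oct-4-en-8-one | O=C1[C@@H]2[C@@H](C(C)C)CC=C(C)[C@@H]2C1 | intermediate
4 | (E)-7-[(dimethylamino)methylidene] derivative of 3 | O=C1[C@@H]2[C@@H](C(C)C)CC=C(C)[C@@H]2/C1=C\N(C)C | intermediate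
5 | methyl (1R,2R,6R)-2-(2,2-dimethoxyethyl)-3-methyl-6-(propan-2-yl)cyclohex-3-ene-1-carboxylate | COC(=O)[C@@H]1[C@@H](C(C)C)CC=C(C)[C@@H]1CC(OC)OC | intermediate
6 | [(1R,2R,6R)-2-(2,2-dimethoxyethyl)-3-methyl-6-(propan-2-yl)cyclohex-3-en-1-yl]methanol | OC[C@@H]1[C@@H](C(C)C)CC=C(C)[C@@H]1CC(OC)OC | intermediate
7 | (3R,4R,5R)-3-(2,2-dimethoxyethyl)-4-(iodomethyl)-2-methyl-5-(propan-2-yl)cyclohex-1-ene | IC[C@@H]1[C@@H](C(C)C)CC=C(C)[C@@H]1CC(OC)OC | intermediate
8 | methyl 2-(furan-2-yl)acetate | COC(=O)Cc1ccco1 | starting material
9 | methyl 2-(5-bromofuran-2-yl)acetate | COC(=O)Cc1ccc(Br)o1 | intermediate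
10 | methyl 2-(5-bromofuran-2-yl)-3-[(1R,2R,6R)-2-(2,2-dimethoxyethyl)-3-methyl-6-(propan-2-yl)cyclohex-3-en-1-yl]propanoate, both C3 epimers | COC(=O)C(C[C@@H]1[C@@H](C(C)C)CC=C(C)[C@@H]1CC(OC)OC)c1ccc(Br)o1 | intermediate
11 | aldehyde of 10 (CH2CHO on C10), both C3 epimers | COC(=O)C(C[C@@H]1[C@@H](C(C)C)CC=C(C)[C@@H]1CC=O)c1ccc(Br)o1 | intermediate
12 | furanophane alcohol: ten-membered carbocycle C1–C10 with C4–C7 as a 2,5-disubstituted furan, CO2Me on C3, OH on C8; both epimers at C3 and at C8 | COC(=O)C1C[C@@H]2[C@@H](C(C)C)CC=C(C)[C@@H]2CC(O)c2ccc1o2 | intermediate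
13 | furanophane ketone (C8=O), both C3 epimers | COC(=O)C1C[C@@H]2[C@@H](C(C)C)CC=C(C)[C@@H]2CC(=O)c2ccc1o2 | intermediate
14 | (8S)-furanophane alcohol, both C3 epimers | COC(=O)C1C[C@@H]2[C@@H](C(C)C)CC=C(C)[C@@H]2C[C@H](O)c2ccc1o2 | intermediate
15 | furan 4,7-endoperoxide of 14 (O–O across C4 and C7, either face) | COC(=O)C1C[C@@H]2[C@@H](C(C)C)CC=C(C)[C@@H]2C[C@H](O)C23C=CC1(OO2)O3 | intermediate
16 | (5Z)-4,7-dioxo-8-hydroxy ten-membered enedione | COC(=O)C1C[C@@H]2[C@@H](C(C)C)CC=C(C)[C@@H]2C[C@H](O)C(=O)/C=C\C1=O | intermediate
17 | bridged pyranone lactol: ring O8–C8–C7(=O)–C6=C5–C4(OH), C3 and C9 tethers cis across O8 | COC(=O)C1C[C@@H]2[C@@H](C(C)C)CC=C(C)[C@@H]2C[C@@H]2O[C@@]1(O)C=CC2=O | intermediate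
18 | bridged pyranone methyl ketal (C4–OMe), C3 either configuration | COC(=O)C1C[C@@H]2[C@@H](C(C)C)CC=C(C)[C@@H]2C[C@@H]2O[C@@]1(OC)C=CC2=O | intermediate
19 | (7S)-methyl carbinol of 18: C7 carries CH3 and OH, OH cis to the C9 tether | COC(=O)C1C[C@@H]2[C@@H](C(C)C)CC=C(C)[C@@H]2C[C@@H]2O[C@@]1(OC)C=C[C@]2(C)O | intermediate
20 | pyranose lactol: C4–OH, O8 in the six-membered ring, C7(CH3)OH | COC(=O)C1C[C@@H]2[C@@H](C(C)C)CC=C(C)[C@@H]2C[C@@H]2O[C@@]1(O)C=C[C@]2(C)O | intermediate
21 | open (5Z)-4-oxo-7,8-dihydroxy ten-membered enone (β-keto ester) | COC(=O)C1C[C@@H]2[C@@H](C(C)C)CC=C(C)[C@@H]2C[C@H](O)[C@@](C)(O)/C=C\C1=O | intermediate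
22 | (1R,3R,4R,7S,8S,10R,14R)-dihydrofuranol hemiketal with free C8–OH (target without the urocanoyl group) | COC(=O)[C@@H]1C[C@@H]2[C@@H](C(C)C)CC=C(C)[C@@H]2C[C@H](O)[C@]2(C)C=C[C@@]1(O)O2 | intermediate
23 | 1-methyl-1H-imidazole-4-carbaldehyde | Cn1cnc(C=O)c1 | starting material
24 | (E)-3-(1-methyl-1H-imidazol-4-yl)prop-2-enoic acid (N-methylurocanic acid) | Cn1cnc(/C=C/C(=O)O)c1 | intermediate
25 | target, CNP0113846.1 | COC(=O)[C@@H]1C[C@@H]2[C@@H](C(C)C)CC=C(C)[C@@H]2C[C@H](OC(=O)/C=C/c2cn(C)cn2)[C@]2(C)C=C[C@@]1(O)O2 | target

**Step count**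

Total steps: 16. Longest linear sequence: 14 (steps 1–6, 8–14, 16).

**Steps most likely to fail**

Step 14. The methyl addition could show poor facial selectivity on the bridged ketal, or the acid stage could stall at a pyranose/furanose mixture or lose water or methanol towards a C3=C4 enol ether. The fallback sets out from 14 and comes back at 22, and it avoids both the pyranone and the ring contraction. The C8 hydroxyl of 14 is silylated (TBSCl, imidazole, DMF) to the silyl ether F1. Photooxygenation gives the endoperoxide F2, and Me2S reduction gives the open (Z)-enedione F3, which cannot close to a pyranone. F3 is treated with MeMgBr (2.2 equiv, THF, −78 °C): the first equivalent turns the β-keto ester into its chelated magnesium enolate, which masks C4 and the ester, and the second should add to the C7 ketone under Felkin–Anh control (bulky, non-chelating silyloxy group anti to the nucleophile), which corresponds to 7S. Work-up should give the C8-silylated hemiketal F4 directly, and TBAF/AcOH would give 22.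

Step 10. The ring closure could lose out to oligomerisation or to reductive loss of bromine, because a strained medium ring is formed. The fallback sets out from 7 (with 8) and comes back at 13, replacing the organochromium closure by an electrophilic aromatic substitution. The enolate of the bromine-free ester 8 is alkylated with 7 to give the furyl ester acetal F5. Acetal hydrolysis gives the aldehyde F6, and Pinnick oxidation (NaClO2, NaH2PO4, 2-methyl-2-butene) gives the carboxylic acid F7. Intramolecular Friedel–Crafts acylation of the free furan 5-position (TFAA, CH2Cl2, high dilution) should then close the ring to ketone 13, by-passing steps 7, 10 and 11.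

Step 12. The conformational bias of the macrocyclic ketone could override catalyst control and lead to hydride delivery from the wrong face. The fallback sets out from 13 and comes back at 14, using inversion at carbon instead of face-selective reduction. Substrate-controlled reduction (NaBH4, CeCl3, MeOH, −78 °C) is run; if it gives the (8R)-alcohol F8, Mitsunobu inversion with 4-nitrobenzoic acid (PPh3, DIAD, THF) gives the (8S)-4-nitrobenzoate F9, and methanolysis (K2CO3, MeOH) gives 14.

**Further compounds**

F1 | step 14 | C8 tert-butyldimethylsilyl ether of 14 | COC(=O)C1C[C@@H]2[C@@H](C(C)C)CC=C(C)[C@@H]2C[C@H](O[Si](C)(C)C(C)(C)C)c2ccc1o2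
F2 | step 14 | furan 4,7-endoperoxide of F1 | COC(=O)C1C[C@@H]2[C@@H](C(C)C)CC=C(C)[C@@H]2C[C@H](O[Si](C)(C)C(C)(C)C)C23C=CC1(OO2)O3
F3 | step 14 | open (5Z)-4,7-dioxo enedione with C8 silyl ether | COC(=O)C1C[C@@H]2[C@@H](C(C)C)CC=C(C)[C@@H]2C[C@H](O[Si](C)(C)C(C)(C)C)C(=O)/C=C\C1=O
F4 | step 14 | C8 silyl ether of 22 | COC(=O)[C@@H]1C[C@@H]2[C@@H](C(C)C)CC=C(C)[C@@H]2C[C@H](O[Si](C)(C)C(C)(C)C)[C@]2(C)C=C[C@@]1(O)O2
F5 | step 10 | bromine-free analogue of 10 (furan-2-yl ester acetal), both C3 epimers | COC(=O)C(C[C@@H]1[C@@H](C(C)C)CC=C(C)[C@@H]1CC(OC)OC)c1ccco1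
F6 | step 10 | aldehyde of F5 | COC(=O)C(C[C@@H]1[C@@H](C(C)C)CC=C(C)[C@@H]1CC=O)c1ccco1
F7 | step 10 | carboxylic acid of F6 (CH2CO2H on C10) | COC(=O)C(C[C@@H]1[C@@H](C(C)C)CC=C(C)[C@@H]1CC(=O)O)c1ccco1
F8 | step 12 | (8R)-furanophane alcohol, C8 epimer of 14 | COC(=O)C1C[C@@H]2[C@@H](C(C)C)CC=C(C)[C@@H]2C[C@@H](O)c2ccc1o2
F9 | step 12 | (8S)-4-nitrobenzoate of 14 | COC(=O)C1C[C@@H]2[C@@H](C(C)C)CC=C(C)[C@@H]2C[C@H](OC(=O)c3ccc(cc3)[N+](=O)[O-])c2ccc1o2
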